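3.16 /M/d is what the delta run gives, between its first two readings, for the wear constant: the daily loss of the pool of L plus Z, divided by L times Z. The zeta run, at a lower charge of L, gives 3.31 /M/d, so we take the loss as proportional to that product; at a held L it is pseudo-first-order in Z.

| setting | delta | zeta | gamma | alpha | maple | birch | elm | cedar |
|---|---|---|---|---|---|---|---|---|
| L | 0.50 M | 0.25 M | 0.38 M | 0.50 M | 0.50 M | 0.50 M | 0.50 M (fed, over 8.00 d) | 0.50 M |
| Q | 0.50 M | 0.50 M | 0.50 M | 0.50 M | 0.500 M | 0.500 M (fed, over 8.00 d) | 0.500 M | 0.500 M |
| G | 0.15 M | 0.15 M | 0.15 M | 0.22 M | 0.150 M | 0.150 M | 0.150 M | 0.150 M |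
| remark | run made earlier | run made earlier | run made earlier | run made earlier | a closed flask charged with all of it at once and left for 8.0 d | a stirred flask in which Q is dosed at a steady rate over 8.00 d without added volume, worked up at 8.0 d | all but L at the start; L goes in evenly over 8.00 d, the run ends at 8.0 d | a single well-mixed tank run continuously and read at steady state, 8.0 d in it on average |
| time |  |  |  |  | 8.0 d | 8.0 d | 8.0 d |  |

- delta (time / d: Z / %, L / %): 1.04: 26.4, 43.1; 2.08: 19.8, 34.9; 3.00: 16.1, 28.1; 4.00: 13.5, 23.9; 5.00: 9.8, 23.8
- zeta (time / d: Z / %, L / %): 1.25: 45.6, 33.2; 2.50: 39.3, 26.4; 4.00: 31.4, 22.6; 5.00: 28.5, 19.9; 6.00: 27.4, 18.1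
- gamma (time / d: Z / %, L / %): 1.25: 33.2, 39.1; 2.50: 25.1, 30.1; 4.00: 18.2, 25.0; 5.00: 18.3, 19.3; 6.00: 15.4, 19.3
- alpha (time / d: Z / %, L / %): 0.625: 27.4, 52.5; 1.67: 19.9, 43.1; 3.00: 13.8, 33.6; 5.00: 8.4, 28.3; 6.00: 6.9, 23.5

(readings scatter by 1 percentage point)

- the stated concentrations are those of everything mixed, before any reaction; amounts are the same in each set-up
- the feed brings no volume worth counting
- the earlier runs were made in a closed, stirred flask

1. the set-up with the highest amount of Z at the outlet or at the end, in percent of the L put in ("none" if the first two lie within 2 percentage points) (maple / birch / elm / cedar / none)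
2. amount of Z at the outlet or at the end, in percent of the L put in, maple
3. amount of Z at the outlet or at the end, in percent of the L put in, birch
4. amount of Z at the outlet or at the end, in percent of the L put in, elm
5. amount of Z at the outlet or at the end, in percent of the L put in, cedar

We compare rates at one moment. Elm takes in L at 0.0625 M/d, but at the levels of delta's first reading the pool would wear at 0.0899 M/d, faster than that feed. So elm's pool should stop growing where wear equals feed. To split that product we need Z per L, and delta's later readings give 0.520. For elm, whose charge matches delta's by the end, this balance then estimates Z at 0.101 M, or 20.2 % of its L. Maple has delta's charge, so we let delta's last pool wear on at the same split and reach 8.46 % Z. In cedar, we set feed equal to outflow plus wear, which at the same split estimates Z at 15.1 %. Birch starts with 0.50 M of L, more than the 0.195 M at elm's balance, so we place it below elm without a number.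

The weak link is the split. Zeta's late readings give 1.47, higher than delta's, so the split moves with the charge, and within delta it drifts down. Delta's last reading gives 0.412, which puts elm at 18.1 %. We commit to elm as best, with its Z between these two estimates.

The forecast, which differs from us on maple and cedar, names elm and gives 6.8 % for maple, 10.5 % for birch, 19 % for elm and 13 % for cedar, arguing of elm “L stays low and Q high, so Z builds up”. The flask gives 7.76 % for maple, 14.1 % for birch, 18.4 % for elm and 14.4 % for cedar, so elm leads.

    L + Q ⇌ Z + X (K = 0.940, k = 0.470 /M/h)
    L + Z → J (k = 0.0740 /M/h)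
    Q + G → E (k = 4.20 /M/h)

Now take elm with its L cut to 0.12 M, everything else held, so that the feed falls to 0.0150 M/d. The wear constant on elm's own final state gives wear at 0.768 of the feed. On the neighbour's final state it gives 0.417, a smaller share. J in the neighbour ends at 16.3 % of the L charged, less than the 48.6 % in elm. L stands at 22.4 %, and Z, now the main holder of the L, reaches 61.3 %.

All runs come from a simulation from invented constants, and the scatter is random.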